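**Retrosynthetic overview**

- The strategy rests on the benzoate ring, where C1 (ester), C2 (OH) and C3 (OH) are contiguous and C3 is the only unsubstituted carbon next to the C2 oxygen. The C3 hydroxyl is therefore installed last, by C–H hydroxylation of a salicylate, in the way salicylate is thought to be oxidised to 2,3-dihydroxybenzoate in plants.
- Key disconnection: the C3–O bond, formed by palladium-catalysed C–H oxygenation directed by a di-tert-butylsilanol tethered on O2. The only ring formed in the route is the temporary five-membered 1,3,2-dioxasilole across O2 and O3 (closed in step 6, opened in step 7); the benzene ring is bought.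
- Ester C(=O)–O bond: transesterification of methyl salicylate with (S)-18-methylicosan-1-ol.
- C16–C17 bond of the chain: copper-catalysed coupling of the Grignard reagent of (S)-1-bromo-2-methylbutane, which supplies the C18 stereocentre, with silyl-protected 16-bromohexadecan-1-ol.

Key step: step 6

Assumption: the oxygen that ends on C3 is counted as coming from an acetate of PhI(OAc)2 (acetoxylation, then acyl transfer to the silanol), and commercial (S)-1-bromo-2-methylbutane is taken to be enantiomerically pure.

**Route**

Step 1
Reactants: 1 16-bromohexadecan-1-ol
Product: 2 [(16-bromohexadecyl)oxy](tert-butyl)dimethylsilane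
Conditions: TBSCl, imidazole, CH2Cl2, rt
Reagents that add atoms: tert-butyldimethylsilyl chloride, CC(C)(C)[Si](C)(C)Cl
Why: Imidazole-promoted O-silylation of a primary alcohol masks the acidic OH that would quench the Grignard reagent of step 2 and leaves the primary bromide untouched.

Step 2
Reactants: 2 [(16-bromohexadecyl)oxy](tert-butyl)dimethylsilane; 3 (S)-1-bromo-2-methylbutane
Product: 5 tert-butyldimethyl{[(S)-18-methylicosyl]oxy}silane, via (S)-(2-methylbutyl)magnesium bromide 4 (not isolated)
Conditions: 3, Mg, THF, 40 °C; then 2, Li2CuCl4 (3 mol%), THF, 0 °C → rt
Reagents that add atoms: magnesium, [Mg] (retained only in intermediate 4)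
Why: Copper-catalysed alkyl–alkyl Grignard cross-coupling with Li2CuCl4 should displace the unhindered primary bromide and form the C16–C17 bond; the C18 stereocentre comes with bromide 3, lies beta to magnesium and is not involved, and the silyl ether is inert.

Step 3
Reactants: 5 tert-butyldimethyl{[(S)-18-methylicosyl]oxy}silane
Product: 6 (S)-18-methylicosan-1-ol
Conditions: p-TsOH·H2O (10 mol%), MeOH/THF 1:1, rt
Reagents that add atoms: none
Why: Acid-catalysed methanolysis of a primary TBS ether should free the alcohol, and nothing else in the saturated chain can react.

Step 4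
Reactants: 6 (S)-18-methylicosan-1-ol; 7 methyl salicylate
Product: 8 (S)-18-methylicosyl 2-hydroxybenzoate
Conditions: Bu2SnO (10 mol%), 7 (5 equiv, neat), 150 °C, N2 sweep (−MeOH)
Reagents that add atoms: none
Why: Tin-catalysed transesterification is driven by the excess of 7 and by removal of methanol; the phenol is not acylated because aryl esters are disfavoured at equilibrium, and the remote stereocentre is unaffected.

Step 5
Reactants: 8 (S)-18-methylicosyl 2-hydroxybenzoate; 9 di-tert-butylsilyl bis(trifluoromethanesulfonate)
Product: 11 (S)-18-methylicosyl 2-{[di-tert-butyl(hydroxy)silyl]oxy}benzoate, via aryloxysilyl triflate 10 (not isolated)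
Conditions: 8 added slowly to 9 (1.3 equiv), 2,6-lutidine (3 equiv), CH2Cl2, 0 °C → rt; then H2O, THF, rt
Reagents that add atoms: water, O
Why: O-silylation of the phenol by a silyl triflate should stop after one substitution because the two tert-butyl groups and the ortho ester block a second aryloxy group; hydrolysis of the remaining Si–OTf bond of 10 then gives a silanol too hindered to condense to a disiloxane.

Step 6
Reactants: 11 (S)-18-methylicosyl 2-{[di-tert-butyl(hydroxy)silyl]oxy}benzoate
Product: 13 (S)-18-methylicosyl 2,2-di-tert-butyl-1,3,2-benzodioxasilole-4-carboxylate, via C3-acetoxy silanol 12 (not isolated)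
Conditions: Pd(OPiv)2 (10 mol%), PhI(OAc)2 (2 equiv), PhMe, 100 °C
Reagents that add atoms: (diacetoxyiodo)benzene, CC(=O)OI(OC(C)=O)c1ccccc1
Why: The silanol binds Pd(OPiv)2 as a silanolate and concerted metalation–deprotonation at C3–H should give a six-membered palladacycle (Pd, C3, C2, O2, Si, O) of divalent palladium; PhI(OAc)2 oxidises it to tetravalent palladium, and C–OAc reductive elimination forms the new C3–O bond in acetate 12. The acetyl group of 12 then passes to the neighbouring silanol and the freed C3 oxygen displaces acetate at silicon with loss of acetic acid, so the five-membered 1,3,2-dioxasilole ring (O2, Si, O3, C3, C2) closes by intramolecular 5-exo substitution at silicon and shields the catechol from further oxidation. The closest known reaction type is the palladium-catalysed, silanol-directed ortho C–H oxygenation of phenols to silicon-protected catechols, which is reported to tolerate electron-poor phenols. No stereocentre is formed, and C18 is remote and untouched. The step needs site selectivity for C3 over C4, C5 and C6, and the substrate secures it: C3–H is the only C–H bond ortho to the silanol-bearing O2, the other ortho carbon C1 carries the ester, the Si–O tether cannot reach further, and the benzoate carbonyl is a much weaker directing group than the silanolate, so palladation at C6 should not compete.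

Step 7
Reactants: 13 (S)-18-methylicosyl 2,2-di-tert-butyl-1,3,2-benzodioxasilole-4-carboxylate
Product: 14 Gentiside H, (S)-18-methylicosyl 2,3-dihydroxybenzoate
Conditions: TBAF (2.5 equiv), AcOH (2.5 equiv), THF, 0 °C → rt, argon
Reagents that add atoms: none
Why: Fluoride-mediated desilylation should cleave both aryl O–Si bonds in turn; acetic acid buffers the catecholate against air oxidation, and the alkyl benzoate is inert to buffered fluoride.

**Compound list**

1 | 16-bromohexadecan-1-ol | OCCCCCCCCCCCCCCCCBr | starting material
2 | [(16-bromohexadecyl)oxy](tert-butyl)dimethylsilane | CC(C)(C)[Si](C)(C)OCCCCCCCCCCCCCCCCBr | intermediate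
3 | (S)-1-bromo-2-methylbutane | CC[C@H](C)CBr | starting material
4 | (S)-(2-methylbutyl)magnesium bromide | CC[C@H](C)C[Mg]Br | intermediate
5 | tert-butyldimethyl{[(S)-18-methylicosyl]oxy}silane | CC[C@H](C)CCCCCCCCCCCCCCCCCO[Si](C)(C)C(C)(C)C | intermediate
6 | (S)-18-methylicosan-1-ol | CC[C@H](C)CCCCCCCCCCCCCCCCCO | intermediate
7 | methyl salicylate | COC(=O)c1ccccc1O | starting material
8 | (S)-18-methylicosyl 2-hydroxybenzoate | CC[C@H](C)CCCCCCCCCCCCCCCCCOC(=O)c1ccccc1O | intermediate
9 | di-tert-butylsilyl bis(trifluoromethanesulfonate) | CC(C)(C)[Si](OS(=O)(=O)C(F)(F)F)(OS(=O)(=O)C(F)(F)F)C(C)(C)C | starting material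
10 | (S)-18-methylicosyl 2-({di-tert-butyl[(trifluoromethanesulfonyl)oxy]silyl}oxy)benzoate | CC[C@H](C)CCCCCCCCCCCCCCCCCOC(=O)c1ccccc1O[Si](OS(=O)(=O)C(F)(F)F)(C(C)(C)C)C(C)(C)C | intermediate
11 | (S)-18-methylicosyl 2-{[di-tert-butyl(hydroxy)silyl]oxy}benzoate | CC[C@H](C)CCCCCCCCCCCCCCCCCOC(=O)c1ccccc1O[Si](O)(C(C)(C)C)C(C)(C)C | intermediate
12 | (S)-18-methylicosyl 3-acetoxy-2-{[di-tert-butyl(hydroxy)silyl]oxy}benzoate | CC[C@H](C)CCCCCCCCCCCCCCCCCOC(=O)c1cccc(OC(C)=O)c1O[Si](O)(C(C)(C)C)C(C)(C)C | intermediate
13 | (S)-18-methylicosyl 2,2-di-tert-butyl-1,3,2-benzodioxasilole-4-carboxylate | CC[C@H](C)CCCCCCCCCCCCCCCCCOC(=O)c1cccc2O[Si](C(C)(C)C)(C(C)(C)C)Oc12 | intermediate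
14 | Gentiside H, (S)-18-methylicosyl 2,3-dihydroxybenzoate | CC[C@H](C)CCCCCCCCCCCCCCCCCOC(=O)c1cccc(O)c1O | target

**Step count and risks**

Total step count: 7. Longest linear sequence: 7 steps, from 1 to 14.

Steps most likely to fail:

1. Step 6. Palladation at the ester-deactivated C3 may be too slow, so that the oxidant is spent unproductively and the silanol tether is lost, either by desilylation or by attack of Si–OH on the neighbouring ester carbonyl with expulsion of the alcohol. The fallback sets out from 6 and gives up the late C–H oxidation by bringing the catechol in ready-made. An Appel reaction (CBr4, PPh3, CH2Cl2, 0 °C → rt) should give (S)-1-bromo-18-methylicosane F1. O-alkylation of the carboxylate of commercial 2,3-dihydroxybenzoic acid with F1 (KHCO3, DMF, 60 °C; bicarbonate deprotonates the acid but not the phenols) should then give 14, where the fallback rejoins the route.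

2. Step 5. A second substitution at silicon, or participation of the neighbouring ester carbonyl at the silyl triflate stage followed by ester cleavage during hydrolysis, could erode the silanol; the aryl O–Si bond could also be lost on work-up. The fallback sets out from 8 and uses a silicon reagent with a single leaving group. Silylation with di-tert-butylchlorosilane (imidazole, DMF, 50 °C) should give (S)-18-methylicosyl 2-[(di-tert-butylsilyl)oxy]benzoate F2. Oxygen insertion into its Si–H bond with dimethyldioxirane (acetone, 0 °C), a known neutral silane-to-silanol oxidation, should give 11, where the fallback rejoins the route.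

3. Step 4. Acyl transfer may stay incomplete because the equilibrium is not driven fully and the hydrogen-bonded, tin-chelated salicylate is a poor acyl donor; material may also be lost on separating the product from excess 7 at high temperature. The fallback sets out from 6 and replaces acyl substitution by alkylation of a carboxylate. A Mitsunobu reaction with salicylic acid (PPh3, DIAD, THF, 0 °C → rt), chemoselective because the carboxylic acid is far more acidic than the phenol, should give 8 directly, where the fallback rejoins the route; it makes no compound outside the list (F0).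

**Further compounds**

F1 | step 6 | (S)-1-bromo-18-methylicosane | CC[C@H](C)CCCCCCCCCCCCCCCCCBr
F2 | step 5 | (S)-18-methylicosyl 2-[(di-tert-butylsilyl)oxy]benzoate | CC[C@H](C)CCCCCCCCCCCCCCCCCOC(=O)c1ccccc1O[SiH](C(C)(C)C)C(C)(C)C
F0 | step 4 | none | none
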